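**Retrosynthetic overview**
1. Feature used: a mirror plane runs through C1 (the carbon bearing the isobutyryl group) and C4–OH of the central benzene ring. It maps the CH2 bridge at C3 onto the one at C5, and one 6-ethyl-4-hydroxy-5-methyl-2-pyrone ring onto the other. Each bridge carbon lies between a phenolic C–OH and the pyrone C4–OH, which is the mark of an o-quinone methide/Michael union as presumed in the biosynthesis.
2. Key disconnection: all four C–CH2 bonds are cut together (aryl C3–CH2, aryl C5–CH2 and twice CH2–C3 of a pyrone). This leaves phlorisobutyrophenone, two C1 units and two copies of the pyrone.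
3. Forward: the unprotected arene is turned in one flask into a twofold o-quinone methide linchpin, and both flanks are captured at the same time (two-directional, biomimetic, pseudo-five-component). The C1 units are parked on the arene, not on the pyrone as in the usual one-bridge-at-a-time drawing, and this shuts off both homo-couplings.
4. Rings: the benzene ring is bought (phloroglucinol, one Friedel–Crafts acylation). The pyrone ring is closed beforehand by triketide-type enol lactonisation of a 3,5-dioxo ester. The key step closes no ring.

Key step: step 4

Remark on the chemistry: the SMILES holds no stereocentre and no stereogenic double bond. The target is achiral, so the compound as drawn is the goal and no step needs stereocontrol.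

**Step 1**
Reactants: 1 phloroglucinol (benzene-1,3,5-triol, anhydrous); 2 isobutyryl chloride (1.0 equiv)
Product: 3 phlorisobutyrophenone (2-methyl-1-(2,4,6-trihydroxyphenyl)propan-1-one)
Conditions: AlCl3 (4 equiv), CH2Cl2/PhNO2, 0 → 45 °C; ice/aq HCl
Reagents that add atoms: none
Why: Friedel–Crafts acylation; the first acyl group is chelated by aluminium and by both ortho oxygens and deactivates the ring, so one equivalent of 2 should give C-monoacylation of the threefold symmetric 1.

**Step 2**
Reactants: 4 methyl 3-oxopentanoate (1.2 equiv); 5 N-methoxy-N-methylpropanamide (1.0 equiv)
Product: 6 methyl 4-methyl-3,5-dioxoheptanoate (keto/enol mixture, C4 configurationally labile)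
Conditions: NaH, THF, 0 °C; n-BuLi, 0 °C; then 5, 0 °C → rt; aq HCl
Reagents that add atoms: none
Why: Weiler dianion acylation with a Weinreb amide; the β-keto ester dianion reacts at its more basic γ-carbon (C4), the chelated tetrahedral adduct survives until the quench and so prevents proton exchange and double addition, and the labile C4 centre vanishes in step 3.

**Step 3**
Reactants: 6 methyl 4-methyl-3,5-dioxoheptanoate
Product: 7 6-ethyl-4-hydroxy-5-methyl-2H-pyran-2-one
Conditions: DBU (1.2 equiv), toluene, 80 °C; aq HCl
Reagents that add atoms: none
Why: base-induced enol lactonisation of a 3,5-dioxo ester (the C5 enolate oxygen attacks the ester carbonyl, 6-exo-trig), driven by loss of methanol and formation of the acidic, aromatic 4-hydroxy-2-pyrone as its DBU salt.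

**Step 4**
Reactants: 3 phlorisobutyrophenone; 7 6-ethyl-4-hydroxy-5-methyl-2H-pyran-2-one (2.2 equiv)
Product: 12 target CNP0277086.0 (3,5-bis[(6-ethyl-4-hydroxy-5-methyl-2-oxo-2H-pyran-3-yl)methyl]phlorisobutyrophenone), via bis-Mannich base 8 (not isolated), via first o-quinone methide 9 (not isolated), via mono-bridged Mannich base 10 (not isolated), via second o-quinone methide 11 (not isolated)
Conditions: (i) CH2(NMe2)2 (3 equiv), EtOH, 0 °C → rt, slow addition of 3; volatiles off in vacuo; (ii) 7, 1,4-dioxane, 90 °C, N2; aq HCl
Reagents that add atoms: bis(dimethylamino)methane, CN(C)CN(C)C (supplies both bridge CH2 carbons; its NMe2 groups appear only in 8, 9 and 10)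
Why: Twofold Mannich reaction followed by twofold o-quinone methide (o-QM)/Michael capture: the acidic phenol 3 ionises the aminal to CH2=NMe2+, which attacks the only two free ring carbons, C3 and C5, to give 8. After the volatile excess aminal and Me2NH are stripped off, the acidic 4-OH of 7 protonates a benzylic nitrogen of 8, the neighbouring phenol oxygen expels Me2NH to give o-QM 9, and the pyronate adds through C3 with rearomatisation to 10; the same events on the mirror-related flank (through 11) complete 12, so four C–C bonds arise in one flask. The closest known reaction types are the C-alkylation of cyclic 1,3-dicarbonyl C–H acids (4-hydroxycoumarins, 4-hydroxy-2-pyrones, tetronic acids) with phenolic Mannich bases through o-QMs and the formaldehyde bridging of acylphloroglucinols. No ring is closed and no stereocentre is formed. The step needs cross-coupling over homo-coupling: arene–arene bridging is suppressed because 3 is added slowly into excess iminium source and 8 has no free aryl C–H, and pyrone–pyrone bridging is suppressed because the C1 units are already bound to the arene and no free formaldehyde equivalent is left when 7 enters. Site selectivity on 7 is fixed by the substrate, since C5 carries methyl and C3 is the only nucleophilic carbon, O-alkylation is reversible, and each C-alkylation regains the benzene ring and O–H···O hydrogen bonds across the bridge.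

**Compound list**
1 | phloroglucinol | Oc1cc(O)cc(O)c1 | starting material
2 | isobutyryl chloride | CC(C)C(=O)Cl | starting material
3 | phlorisobutyrophenone | CC(C)C(=O)c1c(O)cc(O)cc1O | intermediate
4 | methyl 3-oxopentanoate | CCC(=O)CC(=O)OC | starting material
5 | N-methoxy-N-methylpropanamide | CCC(=O)N(C)OC | starting material
6 | methyl 4-methyl-3,5-dioxoheptanoate | CCC(=O)C(C)C(=O)CC(=O)OC | intermediate
7 | 6-ethyl-4-hydroxy-5-methyl-2H-pyran-2-one | CCc1oc(=O)cc(O)c1C | intermediate
8 | 1-{3,5-bis[(dimethylamino)methyl]-2,4,6-trihydroxyphenyl}-2-methylpropan-1-one (bis-Mannich base) | CC(C)C(=O)c1c(O)c(CN(C)C)c(O)c(CN(C)C)c1O | intermediate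
9 | first o-quinone methide (6-methylene-cyclohexa-2,4-dienone from 8 by loss of one Me2NH) | C=C1C(=O)C(C(=O)C(C)C)=C(O)C(CN(C)C)=C1O | intermediate
10 | mono-bridged Mannich base (one pyronylmethyl arm, one CH2NMe2 arm) | CCc1oc(=O)c(Cc2c(O)c(CN(C)C)c(O)c(C(=O)C(C)C)c2O)c(O)c1C | intermediate
11 | second o-quinone methide (from 10 by loss of Me2NH) | C=C1C(=O)C(C(=O)C(C)C)=C(O)C(Cc2c(O)c(C)c(CC)oc2=O)=C1O | intermediate
12 | CNP0277086.0 | CCc1oc(=O)c(Cc2c(O)c(Cc3c(O)c(C)c(CC)oc3=O)c(O)c(C(=O)C(C)C)c2O)c(O)c1C | target

**Total step count:** 4
**Longest linear sequence:** 3 steps (4 → 6 → 7 → 12)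

**Steps most likely to fail**

1. Step 4.
   - What may go wrong: retro-Mannich or trans-aminomethylation may hand the C1 unit from the arene to the pyrone, which then bridges with itself. The sequence may stall after the first capture. Arene–arene bridging may compete during the aminomethylation stage.
   - Fallback: it sets out from 3 and comes back at 12. The C1 unit is fixed on the arene at the aldehyde level, where it cannot migrate.
   - Twofold Duff formylation of 3 (hexamethylenetetramine, TFA, 100 °C, then aq HCl) should give 2,4,6-trihydroxy-5-isobutyrylbenzene-1,3-dicarbaldehyde F1. This is the reaction type that carries phloroglucinol itself to its triformyl derivative.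
   - Organocatalytic three-component reductive alkylation of 7 (2.2 equiv) with F1 and Hantzsch ester (2.2 equiv, L-proline cat., EtOH, rt) should then give 12. It proceeds by Knoevenagel condensation followed by conjugate hydride transfer.

2. Step 2.
   - What may go wrong: the hindered secondary γ-carbanion may add slowly. Proton transfer from the amide α-CH2 may quench the dianion. Early collapse of the tetrahedral adduct may allow further addition.

3. Step 1.
   - What may go wrong: over-acylation, O-acylation without Fries migration, and loss of the polar product on aqueous work-up.
   - Fallback: it sets out from 1 and comes back at 3.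
   - Houben–Hoesch reaction of 1 with isobutyronitrile (ZnCl2, HCl gas, Et2O, 0 °C) should precipitate 2-methyl-1-(2,4,6-trihydroxyphenyl)propan-1-iminium chloride F2. Its positive charge stops a second attack.
   - Hydrolysis in boiling water should give 3.

**Further compounds**
F1 | step 4 | 2,4,6-trihydroxy-5-isobutyrylbenzene-1,3-dicarbaldehyde | CC(C)C(=O)c1c(O)c(C=O)c(O)c(C=O)c1O
F2 | step 1 | 2-methyl-1-(2,4,6-trihydroxyphenyl)propan-1-iminium chloride | CC(C)C(=[NH2+])c1c(O)cc(O)cc1O.[Cl-]
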